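**Retrosynthetic overview**
- The strategy rests on ring B: a cyclohexene whose C8=C9 double bond lies between oxygen-bearing C7 and the quaternary C10, with a second oxygen on C6. This is the pattern of a Diels–Alder adduct of a C7–C10 1-silyloxy diene with a C5=C6 dienophile, the C6 oxygen being carried as a nitro group.
- Key disconnection: C5–C10 and C6–C7, leading back to an acyclic (E)-nitroalkene tethered through C1–C4 to an (E)-silyloxy diene. Rings A and B close together in one intramolecular cycloaddition; no ring exists before it.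
- After the cycloaddition: nitro to C6 ketone, hydride from the α face to the 6β-ol, acetylation, desilylation, isovalerylation at the 7α-ol, release of the C15 acid.
- Before it: the C9=C10 geometry comes from anti-carbomagnesiation/iodination of but-2-yn-1-ol, C1–C10 from a B-alkyl Suzuki–Miyaura coupling, the side chain from acetoacetate dianion alkylation, enol phosphate and cuprate, the C7 oxygen from hydroboration, the nitroalkene from a Henry reaction.

Key step: step 15

Remark: carbons carry labdane numbers (C1–C20) from the first step on, and the C15 acid is carried as its 2-(trimethylsilyl)ethyl ester because an allyl ester would be hydroborated in step 9.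

**Route**

Step 1
Reactants: 1 but-2-yn-1-ol; 2 isopropenylmagnesium bromide
Product: 4 (2Z)-3-iodo-2-(prop-1-en-2-yl)but-2-en-1-ol, via magnesium chelate 3 (not isolated)
Conditions: CuI (10 mol %), THF, 0 °C → reflux; then I2, THF, −78 → 0 °C
Reagents that add atoms: iodine, II
Why: Copper-assisted anti-carbomagnesiation of the propargylic alkoxide puts the alkenyl group on the alkyne carbon next to the carbinol (future C9) and magnesium on the distal carbon (future C10) in a five-membered chelate, so iodinolysis with retention should give the Z iodide with iodine cis to CH2OH and the C10 methyl cis to the isopropenyl group, the geometry C9=C10 needs.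

Step 2
Reactants: 5 2,2-dimethylpent-4-enal
Product: 6 5,5-dimethoxy-4,4-dimethylpent-1-ene
Conditions: HC(OMe)3, MeOH, TsOH·H2O (cat.), rt
Reagents that add atoms: trimethyl orthoformate, COC(OC)OC
Why: Acid-catalysed acetalisation with an orthoformate masks the non-enolisable C5 aldehyde against the borane, carbanion and cuprate steps that follow.

Step 3
Reactants: 6 5,5-dimethoxy-4,4-dimethylpent-1-ene; 4 (2Z)-3-iodo-2-(prop-1-en-2-yl)but-2-en-1-ol
Product: 8 (2Z)-8,8-dimethoxy-3,7,7-trimethyl-2-(prop-1-en-2-yl)oct-2-en-1-ol, via B-alkyl-9-BBN 7 (not isolated)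
Conditions: 9-BBN, THF, 0 °C → rt; then 4, PdCl2(dppf) (5 mol %), AsPh3, Cs2CO3, DMF/H2O, rt → 45 °C
Reagents that add atoms: none
Why: B-alkyl Suzuki–Miyaura coupling: 9-BBN adds to the terminal alkene of 6 at its CH2 end and the primary alkylborane couples with the alkenyl iodide with retention of double-bond geometry, forming C1–C10 and leaving the hydroxyl free.

Step 4
Reactants: 8 (2Z)-8,8-dimethoxy-3,7,7-trimethyl-2-(prop-1-en-2-yl)oct-2-en-1-ol
Product: 9 (6Z)-7-(bromomethyl)-1,1-dimethoxy-2,2,6,8-tetramethylnona-6,8-diene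
Conditions: CBr4, PPh3, CH2Cl2, −20 → 0 °C
Reagents that add atoms: carbon tetrabromide, BrC(Br)(Br)Br
Why: Appel bromination of the primary allylic alcohol runs under neutral conditions that spare the acetal and the diene.

Step 5
Reactants: 10 2,2,6-trimethyl-4H-1,3-dioxin-4-one; 11 2-(trimethylsilyl)ethanol
Product: 13 2-(trimethylsilyl)ethyl 3-oxobutanoate, via acetylketene 12 (not isolated)
Conditions: toluene, 110 °C (acetone distilled off)
Reagents that add atoms: none
Why: Thermal retro-[4+2] fragmentation of the dioxinone releases acetylketene, which the alcohol traps to give the β-keto ester (acetoacetylation).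

Step 6
Reactants: 13 2-(trimethylsilyl)ethyl 3-oxobutanoate; 9 (6Z)-7-(bromomethyl)-1,1-dimethoxy-2,2,6,8-tetramethylnona-6,8-diene
Product: 15 2-(trimethylsilyl)ethyl (6E)-12,12-dimethoxy-7,11,11-trimethyl-3-oxo-6-(prop-1-en-2-yl)dodec-6-enoate, via dianion 14 (not isolated)
Conditions: NaH, THF, 0 °C; n-BuLi, 0 °C; then 9, 0 °C → rt; then H2O
Reagents that add atoms: none
Why: γ-Alkylation of the acetoacetate dianion: the more basic terminal carbanion displaces the primary allylic bromide by SN2 and forms C11–C12.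

Step 7
Reactants: 15 2-(trimethylsilyl)ethyl (6E)-12,12-dimethoxy-7,11,11-trimethyl-3-oxo-6-(prop-1-en-2-yl)dodec-6-enoate
Product: 17 2-(trimethylsilyl)ethyl (2Z,6E)-3-(diethoxyphosphoryloxy)-12,12-dimethoxy-7,11,11-trimethyl-6-(prop-1-en-2-yl)dodeca-2,6-dienoate, via sodium enolate 16 (not isolated)
Conditions: NaH, Et2O, 0 °C; then ClP(O)(OEt)2, 0 °C → rt
Reagents that add atoms: diethyl chlorophosphate, CCOP(=O)(Cl)OCC
Why: O-phosphorylation of the chelated sodium enolate in ether should give the Z enol phosphate, with the phosphate cis to the ester.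

Step 8
Reactants: 17 2-(trimethylsilyl)ethyl (2Z,6E)-3-(diethoxyphosphoryloxy)-12,12-dimethoxy-7,11,11-trimethyl-6-(prop-1-en-2-yl)dodeca-2,6-dienoate
Product: 18 2-(trimethylsilyl)ethyl (2E,6E)-12,12-dimethoxy-3,7,11,11-tetramethyl-6-(prop-1-en-2-yl)dodeca-2,6-dienoate
Conditions: Me2CuLi, Et2O, −78 → −45 °C
Reagents that add atoms: lithium dimethylcuprate, [Li+].C[Cu-]C
Why: The cuprate replaces the enol phosphate by addition–elimination with retention, so the new C13 methyl ends cis to the ester and the 13E enoate should result.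

Step 9
Reactants: 18 2-(trimethylsilyl)ethyl (2E,6E)-12,12-dimethoxy-3,7,11,11-tetramethyl-6-(prop-1-en-2-yl)dodeca-2,6-dienoate
Product: 20 2-(trimethylsilyl)ethyl (2E,6E)-6-(1-hydroxypropan-2-yl)-12,12-dimethoxy-3,7,11,11-tetramethyldodeca-2,6-dienoate (racemic at C8), via alkylborane 19 (not isolated)
Conditions: 9-BBN, THF, 0 °C → rt; then NaBO3·4H2O, H2O, rt
Reagents that add atoms: sodium perborate, [Na+].[O-]OB=O
Why: Hydroboration–oxidation: 9-BBN should add only to the 1,1-disubstituted terminal alkene with boron on C7, leaving the tetrasubstituted and the ester-conjugated alkenes untouched; the new centre at C8 forms as a racemate and is removed again in step 12.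

Step 10
Reactants: 20 2-(trimethylsilyl)ethyl (2E,6E)-6-(1-hydroxypropan-2-yl)-12,12-dimethoxy-3,7,11,11-tetramethyldodeca-2,6-dienoate
Product: 21 2-(trimethylsilyl)ethyl (2E,6E)-6-(1-hydroxypropan-2-yl)-3,7,11,11-tetramethyl-12-oxododeca-2,6-dienoate
Conditions: TsOH·H2O (10 mol %), THF/H2O, rt
Reagents that add atoms: water, O
Why: Mild acid hydrolysis of the dimethyl acetal frees the C5 aldehyde before the acid-sensitive β,γ-unsaturated aldehyde and the silyl enol ether exist.

Step 11
Reactants: 21 2-(trimethylsilyl)ethyl (2E,6E)-6-(1-hydroxypropan-2-yl)-3,7,11,11-tetramethyl-12-oxododeca-2,6-dienoate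
Product: 22 2-(trimethylsilyl)ethyl (2E,6E)-3,7,11,11-tetramethyl-12-oxo-6-(1-oxopropan-2-yl)dodeca-2,6-dienoate (racemic at C8)
Conditions: Dess–Martin periodinane, pyridine, CH2Cl2, 0 °C
Reagents that add atoms: none
Why: Dess–Martin oxidation buffered with pyridine should give the β,γ-unsaturated C7 aldehyde without moving the C9=C10 bond into conjugation; the product is used at once.

Step 12
Reactants: 22 2-(trimethylsilyl)ethyl (2E,6E)-3,7,11,11-tetramethyl-12-oxo-6-(1-oxopropan-2-yl)dodeca-2,6-dienoate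
Product: 23 2-(trimethylsilyl)ethyl (2E,6E)-6-[(1E)-1-(tert-butyldimethylsilyloxy)prop-1-en-2-yl]-3,7,11,11-tetramethyl-12-oxododeca-2,6-dienoate
Conditions: Et3N (3 equiv), TBSOTf (1.1 equiv), CH2Cl2, −78 °C; cold aq. NaHCO3 quench
Reagents that add atoms: tert-butyldimethylsilyl trifluoromethanesulfonate, CC(C)(C)[Si](C)(C)OS(=O)(=O)C(F)(F)F
Why: Soft enolisation with silyl triflate and amine: only the C7 aldehyde has an α-hydrogen (the C5 aldehyde has none), and O-silylation should favour the E enol ether with the bulky alkenyl group trans to oxygen, the C9=C10 geometry being untouched.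

Step 13
Reactants: 23 2-(trimethylsilyl)ethyl (2E,6E)-6-[(1E)-1-(tert-butyldimethylsilyloxy)prop-1-en-2-yl]-3,7,11,11-tetramethyl-12-oxododeca-2,6-dienoate; 24 nitromethane
Product: 25 2-(trimethylsilyl)ethyl (2E,6E)-6-[(1E)-1-(tert-butyldimethylsilyloxy)prop-1-en-2-yl]-12-hydroxy-3,7,11,11-tetramethyl-13-nitrotrideca-2,6-dienoate (racemic at C5)
Conditions: MeNO2 (10 equiv), 1,1,3,3-tetramethylguanidine (20 mol %), THF, 0 °C → rt
Reagents that add atoms: none
Why: Henry (nitroaldol) addition to the non-enolisable neopentyl aldehyde under a catalytic non-nucleophilic base that the silyl dienol ether tolerates; the carbinol centre is lost in step 14.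

Step 14
Reactants: 25 2-(trimethylsilyl)ethyl (2E,6E)-6-[(1E)-1-(tert-butyldimethylsilyloxy)prop-1-en-2-yl]-12-hydroxy-3,7,11,11-tetramethyl-13-nitrotrideca-2,6-dienoate
Product: 27 2-(trimethylsilyl)ethyl (2E,6E,12E)-6-[(1E)-1-(tert-butyldimethylsilyloxy)prop-1-en-2-yl]-3,7,11,11-tetramethyl-13-nitrotrideca-2,6,12-trienoate, via mesylate 26 (not isolated)
Conditions: MsCl, Et3N, CH2Cl2, −20 → 0 °C
Reagents that add atoms: none
Why: Mesylation and E1cB elimination of the β-nitro alcohol should give the E nitroalkene, which has no γ-hydrogen and so cannot isomerise.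

Step 15
Reactants: 27 2-(trimethylsilyl)ethyl (2E,6E,12E)-6-[(1E)-1-(tert-butyldimethylsilyloxy)prop-1-en-2-yl]-3,7,11,11-tetramethyl-13-nitrotrideca-2,6,12-trienoate
Product: 28 2-(trimethylsilyl)ethyl (13E)-7α-(tert-butyldimethylsilyloxy)-6α-nitrolabda-8,13-dien-15-oate (5α-H, 10β-CH3, trans-fused)
Conditions: 1,1′-(trans-cyclohexane-1,2-diyl)bis{3-[3,5-bis(trifluoromethyl)phenyl]thiourea} (20 mol %), 4 Å molecular sieves, toluene, −20 °C → rt
Reagents that add atoms: none
Why: Proposed new method: the bis-thiourea is expected to bind both nitro oxygens of 27 and lower the LUMO of the C5=C6 nitroalkene, so that a concerted but asynchronous [4+2] cycloaddition with the C7–C10 silyloxy diene runs below the temperature of the thermal background, the C5–C10 bond (nitroalkene β-carbon to the fully substituted diene terminus) forming ahead of C6–C7; the closest known reactions are the thermal intramolecular Diels–Alder reaction of nitroalkene trienes to trans-decalins and the intermolecular nitroalkene Diels–Alder reaction catalysed by chiral double hydrogen-bond donors. Ring B closes as the cyclohexene of the cycloadduct, and ring A closes in the same event through the four-carbon tether C1–C4 that links diene terminus C10 to dienophile carbon C5 (fused 1,3,9-decatriene mode, helped by the gem-dimethyl group on C4). The relative configuration follows from the geometry of 27: the E enol ether holds OTBS on the outside of the diene, so C7–O ends cis to the C10–C1 bond and trans to the C10 methyl (7α); the E nitroalkene keeps C4 and NO2 trans; and the endo-nitro, tether-exo transition state puts NO2 cis to OTBS (6α) and gives the trans ring fusion (5α-H, 10β-CH3). The absolute configuration rests on the catalyst alone, which must shield one face of the hydrogen-bonded nitroalkene as it folds under the diene; this diene-face selection is the unproven element, and the catalyst enantiomer is chosen to give the 10β-methyl series. The step needs endo over exo and one diene face: the first is secured by the tether, the E,E geometry and the hydrogen-bond activation, the second only by the catalyst, while any 1Z enol ether isomer should stay unreacted because its s-cis form is blocked.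

Step 16
Reactants: 28 2-(trimethylsilyl)ethyl (13E)-7α-(tert-butyldimethylsilyloxy)-6α-nitrolabda-8,13-dien-15-oate
Product: 30 2-(trimethylsilyl)ethyl (13E)-7α-(tert-butyldimethylsilyloxy)-6-oxolabda-8,13-dien-15-oate, via potassium nitronate 29 (not isolated)
Conditions: KOtBu (1.05 equiv), THF, −40 °C; then aq. TiCl3, NH4OAc (pH 5–6), THF/H2O, 0 °C → rt
Reagents that add atoms: water, O
Why: Reductive Nef reaction: the nitronate is reduced by trivalent titanium to the imine, which is hydrolysed in the acetate buffer to the C6 ketone; C6 becomes trigonal and C5, C7 and C10 are not touched.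

Step 17
Reactants: 30 2-(trimethylsilyl)ethyl (13E)-7α-(tert-butyldimethylsilyloxy)-6-oxolabda-8,13-dien-15-oate
Product: 31 2-(trimethylsilyl)ethyl (13E)-7α-(tert-butyldimethylsilyloxy)-6β-hydroxylabda-8,13-dien-15-oate
Conditions: NaBH4, MeOH/THF, −20 → 0 °C
Reagents that add atoms: none
Why: Borohydride reduction: the syn-axial methyl groups on C10 and C4 screen the β face of C6, so hydride should add from the α face and give the axial 6β-alcohol, the low temperature limiting enolisation towards C7.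

Step 18
Reactants: 31 2-(trimethylsilyl)ethyl (13E)-7α-(tert-butyldimethylsilyloxy)-6β-hydroxylabda-8,13-dien-15-oate
Product: 32 2-(trimethylsilyl)ethyl (13E)-6β-acetoxy-7α-(tert-butyldimethylsilyloxy)labda-8,13-dien-15-oate
Conditions: Ac2O, DMAP, pyridine, 40 °C
Reagents that add atoms: acetic anhydride, CC(=O)OC(C)=O
Why: DMAP-catalysed acetylation of the hindered axial alcohol; the trans-diaxial silyl ether cannot migrate.

Step 19
Reactants: 32 2-(trimethylsilyl)ethyl (13E)-6β-acetoxy-7α-(tert-butyldimethylsilyloxy)labda-8,13-dien-15-oate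
Product: 33 2-(trimethylsilyl)ethyl (13E)-6β-acetoxy-7α-hydroxylabda-8,13-dien-15-oate
Conditions: HF·pyridine, pyridine, THF, 0 °C → rt
Reagents that add atoms: none
Why: Buffered HF·pyridine desilylation cleaves the secondary allylic silyl ether and should leave the acetate and the 2-(trimethylsilyl)ethyl ester, the trans-diaxial arrangement preventing acetyl migration.

Step 20
Reactants: 33 2-(trimethylsilyl)ethyl (13E)-6β-acetoxy-7α-hydroxylabda-8,13-dien-15-oate
Product: 34 2-(trimethylsilyl)ethyl (13E)-6β-acetoxy-7α-(3-methylbutanoyloxy)labda-8,13-dien-15-oate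
Conditions: 3-methylbutanoic anhydride, DMAP, Et3N, CH2Cl2, rt
Reagents that add atoms: 3-methylbutanoic anhydride, CC(C)CC(=O)OC(=O)CC(C)C
Why: DMAP-catalysed acylation of the 7α-alcohol, with retention at C7 since only the O–H bond is broken.

Step 21
Reactants: 34 2-(trimethylsilyl)ethyl (13E)-6β-acetoxy-7α-(3-methylbutanoyloxy)labda-8,13-dien-15-oate
Product: 35 (13E)-6β-acetoxy-7α-(3-methylbutanoyloxy)labda-8,13-dien-15-oic acid
Conditions: TBAF, THF, 0 °C → rt; 0.1 M HCl work-up
Reagents that add atoms: none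
Why: Fluoride-induced fragmentation of the 2-(trimethylsilyl)ethyl ester (attack at silicon, loss of ethene) should release the carboxylic acid without touching the acetate or the isovalerate.

**Compound list**
1 | but-2-yn-1-ol | CC#CCO | starting material
2 | isopropenylmagnesium bromide (prop-1-en-2-ylmagnesium bromide) | CC(=C)[Mg]Br | starting material
3 | 3-methyl-4-(prop-1-en-2-yl)-2,5-dihydro-1,2-oxamagnesole (cyclic alkenylmagnesium alkoxide, Mg on future C10) | CC1=C(C(C)=C)CO[Mg]1 | intermediate (not isolated)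
4 | (2Z)-3-iodo-2-(prop-1-en-2-yl)but-2-en-1-ol | OC/C(C(C)=C)=C(C)\I | intermediate
5 | 2,2-dimethylpent-4-enal | C=CCC(C)(C)C=O | starting material
6 | 5,5-dimethoxy-4,4-dimethylpent-1-ene | C=CCC(C)(C)C(OC)OC | intermediate
7 | 9-(5,5-dimethoxy-4,4-dimethylpentyl)-9-borabicyclo[3.3.1]nonane | C1CCC2CCCC1B2CCCC(C)(C)C(OC)OC | intermediate (not isolated)
8 | (2Z)-8,8-dimethoxy-3,7,7-trimethyl-2-(prop-1-en-2-yl)oct-2-en-1-ol | OC/C(C(C)=C)=C(C)\CCCC(C)(C)C(OC)OC | intermediate
9 | (6Z)-7-(bromomethyl)-1,1-dimethoxy-2,2,6,8-tetramethylnona-6,8-diene | BrC/C(C(C)=C)=C(C)\CCCC(C)(C)C(OC)OC | intermediate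
10 | 2,2,6-trimethyl-4H-1,3-dioxin-4-one | CC1=CC(=O)OC(C)(C)O1 | starting material
11 | 2-(trimethylsilyl)ethanol | C[Si](C)(C)CCO | starting material
12 | acetylketene | CC(=O)C=C=O | intermediate (not isolated)
13 | 2-(trimethylsilyl)ethyl 3-oxobutanoate | CC(=O)CC(=O)OCC[Si](C)(C)C | intermediate
14 | sodium lithium 2,4-dianion of 13 | [Na+].[Li+].[CH2-]C(=O)[CH-]C(=O)OCC[Si](C)(C)C | intermediate (not isolated)
15 | 2-(trimethylsilyl)ethyl (6E)-12,12-dimethoxy-7,11,11-trimethyl-3-oxo-6-(prop-1-en-2-yl)dodec-6-enoate | C=C(C)/C(CCC(=O)CC(=O)OCC[Si](C)(C)C)=C(C)/CCCC(C)(C)C(OC)OC | intermediate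
16 | sodium Z-enolate of 15 | [Na+].C=C(C)/C(CC/C([O-])=C/C(=O)OCC[Si](C)(C)C)=C(C)/CCCC(C)(C)C(OC)OC | intermediate (not isolated)
17 | 2-(trimethylsilyl)ethyl (2Z,6E)-3-(diethoxyphosphoryloxy)-12,12-dimethoxy-7,11,11-trimethyl-6-(prop-1-en-2-yl)dodeca-2,6-dienoate | C=C(C)/C(CC/C(OP(=O)(OCC)OCC)=C/C(=O)OCC[Si](C)(C)C)=C(C)/CCCC(C)(C)C(OC)OC | intermediate
18 | 2-(trimethylsilyl)ethyl (2E,6E)-12,12-dimethoxy-3,7,11,11-tetramethyl-6-(prop-1-en-2-yl)dodeca-2,6-dienoate | C=C(C)/C(CC/C(C)=C/C(=O)OCC[Si](C)(C)C)=C(C)/CCCC(C)(C)C(OC)OC | intermediate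
19 | 9-BBN adduct of 18 with boron on C7 (the former terminal CH2 of the isopropenyl group) | C1CCC2CCCC1B2CC(C)/C(CC/C(C)=C/C(=O)OCC[Si](C)(C)C)=C(C)/CCCC(C)(C)C(OC)OC | intermediate (not isolated)
20 | 2-(trimethylsilyl)ethyl (2E,6E)-6-(1-hydroxypropan-2-yl)-12,12-dimethoxy-3,7,11,11-tetramethyldodeca-2,6-dienoate, racemic at C8 | OCC(C)/C(CC/C(C)=C/C(=O)OCC[Si](C)(C)C)=C(C)/CCCC(C)(C)C(OC)OC | intermediate
21 | 2-(trimethylsilyl)ethyl (2E,6E)-6-(1-hydroxypropan-2-yl)-3,7,11,11-tetramethyl-12-oxododeca-2,6-dienoate, racemic at C8 | OCC(C)/C(CC/C(C)=C/C(=O)OCC[Si](C)(C)C)=C(C)/CCCC(C)(C)C=O | intermediate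
22 | 2-(trimethylsilyl)ethyl (2E,6E)-3,7,11,11-tetramethyl-12-oxo-6-(1-oxopropan-2-yl)dodeca-2,6-dienoate, racemic at C8 | O=CC(C)/C(CC/C(C)=C/C(=O)OCC[Si](C)(C)C)=C(C)/CCCC(C)(C)C=O | intermediate
23 | 2-(trimethylsilyl)ethyl (2E,6E)-6-[(1E)-1-(tert-butyldimethylsilyloxy)prop-1-en-2-yl]-3,7,11,11-tetramethyl-12-oxododeca-2,6-dienoate | CC(C)(C)[Si](C)(C)O/C=C(C)/C(CC/C(C)=C/C(=O)OCC[Si](C)(C)C)=C(C)/CCCC(C)(C)C=O | intermediate
24 | nitromethane | C[N+](=O)[O-] | starting material
25 | 2-(trimethylsilyl)ethyl (2E,6E)-6-[(1E)-1-(tert-butyldimethylsilyloxy)prop-1-en-2-yl]-12-hydroxy-3,7,11,11-tetramethyl-13-nitrotrideca-2,6-dienoate, racemic at C5 | CC(C)(C)[Si](C)(C)O/C=C(C)/C(CC/C(C)=C/C(=O)OCC[Si](C)(C)C)=C(C)/CCCC(C)(C)C(O)C[N+](=O)[O-] | intermediate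
26 | methanesulfonate of 25 | CC(C)(C)[Si](C)(C)O/C=C(C)/C(CC/C(C)=C/C(=O)OCC[Si](C)(C)C)=C(C)/CCCC(C)(C)C(OS(C)(=O)=O)C[N+](=O)[O-] | intermediate (not isolated)
27 | 2-(trimethylsilyl)ethyl (2E,6E,12E)-6-[(1E)-1-(tert-butyldimethylsilyloxy)prop-1-en-2-yl]-3,7,11,11-tetramethyl-13-nitrotrideca-2,6,12-trienoate (key-step precursor) | CC(C)(C)[Si](C)(C)O/C=C(C)/C(CC/C(C)=C/C(=O)OCC[Si](C)(C)C)=C(C)/CCCC(C)(C)/C=C/[N+](=O)[O-] | intermediate
28 | 2-(trimethylsilyl)ethyl (13E)-7α-(tert-butyldimethylsilyloxy)-6α-nitrolabda-8,13-dien-15-oate (5α-H, 10β-CH3) | [O-][N+](=O)[C@H]1[C@@H](O[Si](C)(C)C(C)(C)C)C(C)=C(CC/C(C)=C/C(=O)OCC[Si](C)(C)C)[C@@]2(C)CCCC(C)(C)[C@H]12 | intermediate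
29 | potassium nitronate of 28 | [K+].[O-][N+]([O-])=C1[C@@H](O[Si](C)(C)C(C)(C)C)C(C)=C(CC/C(C)=C/C(=O)OCC[Si](C)(C)C)[C@@]2(C)CCCC(C)(C)[C@H]12 | intermediate (not isolated)
30 | 2-(trimethylsilyl)ethyl (13E)-7α-(tert-butyldimethylsilyloxy)-6-oxolabda-8,13-dien-15-oate | O=C1[C@@H](O[Si](C)(C)C(C)(C)C)C(C)=C(CC/C(C)=C/C(=O)OCC[Si](C)(C)C)[C@@]2(C)CCCC(C)(C)[C@H]12 | intermediate
31 | 2-(trimethylsilyl)ethyl (13E)-7α-(tert-butyldimethylsilyloxy)-6β-hydroxylabda-8,13-dien-15-oate | O[C@@H]1[C@@H](O[Si](C)(C)C(C)(C)C)C(C)=C(CC/C(C)=C/C(=O)OCC[Si](C)(C)C)[C@@]2(C)CCCC(C)(C)[C@H]12 | intermediate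
32 | 2-(trimethylsilyl)ethyl (13E)-6β-acetoxy-7α-(tert-butyldimethylsilyloxy)labda-8,13-dien-15-oate | CC(=O)O[C@@H]1[C@@H](O[Si](C)(C)C(C)(C)C)C(C)=C(CC/C(C)=C/C(=O)OCC[Si](C)(C)C)[C@@]2(C)CCCC(C)(C)[C@H]12 | intermediate
33 | 2-(trimethylsilyl)ethyl (13E)-6β-acetoxy-7α-hydroxylabda-8,13-dien-15-oate | CC(=O)O[C@@H]1[C@@H](O)C(C)=C(CC/C(C)=C/C(=O)OCC[Si](C)(C)C)[C@@]2(C)CCCC(C)(C)[C@H]12 | intermediate
34 | 2-(trimethylsilyl)ethyl (13E)-6β-acetoxy-7α-(3-methylbutanoyloxy)labda-8,13-dien-15-oate | CC(=O)O[C@@H]1[C@@H](OC(=O)CC(C)C)C(C)=C(CC/C(C)=C/C(=O)OCC[Si](C)(C)C)[C@@]2(C)CCCC(C)(C)[C@H]12 | intermediate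
35 | (13E)-6β-acetoxy-7α-(3-methylbutanoyloxy)labda-8,13-dien-15-oic acid (CNP0328312.2) | CC(=O)O[C@@H]1[C@@H](OC(=O)CC(C)C)C(C)=C(CC/C(C)=C/C(=O)O)[C@@]2(C)CCCC(C)(C)[C@H]12 | target

**Step count**
Total: 21 steps. Longest linear sequence: 19 steps (steps 1, 3, 4 and 6–21, from but-2-yn-1-ol); steps 2 and 5 are one-step side branches.

**Steps most likely to fail**

1. Step 15 (key cycloaddition). The catalyst may fail to tell the two diene faces apart, or the uncatalysed cycloaddition may run beside it and erode the enantiomeric purity; the fully substituted diene terminus may also need more heat than hydrogen bonding survives. The fallback sets out from 27 and comes back at 28. Compound 27 would be cyclised without catalyst (toluene, BHT, 90–110 °C, sealed vessel), the known thermal mode of nitroalkene intramolecular Diels–Alder reactions. The same endo-nitro, tether-exo preference should give the racemate, that is 28 together with its mirror image ent-28 F1. The two would be separated by preparative chromatography on a chiral stationary phase (amylose tris(3,5-dimethylphenylcarbamate), CO2/isopropanol), and 28 goes on to step 16.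

2. Step 16 (Nef reaction). The 7-silyloxy group, whose C–O bond is axial and aligned with the nitronate π system, may be lost by β-elimination from the nitronate, and deprotonation of the shielded axial H-6 may be slow. The fallback sets out from 28 and comes back at 30, and avoids a stoichiometric strong base. The nitro group would be reduced to the oxime with the tin thiolate reagent (SnCl2·2H2O, PhSH, Et3N, MeCN, rt), giving 2-(trimethylsilyl)ethyl (13E)-7α-(tert-butyldimethylsilyloxy)-6-(hydroxyimino)labda-8,13-dien-15-oate F2. The oxime would then be cleaved reductively (aq. TiCl3, NH4OAc, dioxane, rt) to ketone 30.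

3. Step 12 (enol silylation of the dialdehyde). Silyl triflate may promote an intramolecular Mukaiyama aldol attack of the new dienol ether, through C10, on the free C5 aldehyde. The fallback sets out from 21 and comes back at 27, and changes the order so that no aldehyde is free when the dienol ether forms.
   - The primary alcohol of 21 is capped (TESCl, imidazole, CH2Cl2) to give triethylsilyl ether F3.
   - The C5 aldehyde is taken through the Henry reaction (MeNO2, tetramethylguanidine) to nitro alcohol F4.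
   - Dehydration (MsCl, Et3N) gives nitroalkene F5.
   - The triethylsilyl group is removed (PPTS, MeOH, 0 °C) to give alcohol F6.
   - Buffered Dess–Martin oxidation gives aldehyde F7.
   - Enol silylation (Et3N, TBSOTf, CH2Cl2, −78 °C) then gives 27 directly, which enters step 15.

**Further compounds**
F1 | step 15 | ent-28, 2-(trimethylsilyl)ethyl (13E)-7-(tert-butyldimethylsilyloxy)-6-nitrolabda-8,13-dien-15-oate of the mirror-image series | [O-][N+](=O)[C@@H]1[C@H](O[Si](C)(C)C(C)(C)C)C(C)=C(CC/C(C)=C/C(=O)OCC[Si](C)(C)C)[C@]2(C)CCCC(C)(C)[C@@H]12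
F2 | step 16 | 2-(trimethylsilyl)ethyl (13E)-7α-(tert-butyldimethylsilyloxy)-6-(hydroxyimino)labda-8,13-dien-15-oate | ON=C1[C@@H](O[Si](C)(C)C(C)(C)C)C(C)=C(CC/C(C)=C/C(=O)OCC[Si](C)(C)C)[C@@]2(C)CCCC(C)(C)[C@H]12
F3 | step 12 | 2-(trimethylsilyl)ethyl (2E,6E)-3,7,11,11-tetramethyl-12-oxo-6-[1-(triethylsilyloxy)propan-2-yl]dodeca-2,6-dienoate | CC[Si](CC)(CC)OCC(C)/C(CC/C(C)=C/C(=O)OCC[Si](C)(C)C)=C(C)/CCCC(C)(C)C=O
F4 | step 12 | 2-(trimethylsilyl)ethyl (2E,6E)-12-hydroxy-3,7,11,11-tetramethyl-13-nitro-6-[1-(triethylsilyloxy)propan-2-yl]trideca-2,6-dienoate | CC[Si](CC)(CC)OCC(C)/C(CC/C(C)=C/C(=O)OCC[Si](C)(C)C)=C(C)/CCCC(C)(C)C(O)C[N+](=O)[O-]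
F5 | step 12 | 2-(trimethylsilyl)ethyl (2E,6E,12E)-3,7,11,11-tetramethyl-13-nitro-6-[1-(triethylsilyloxy)propan-2-yl]trideca-2,6,12-trienoate | CC[Si](CC)(CC)OCC(C)/C(CC/C(C)=C/C(=O)OCC[Si](C)(C)C)=C(C)/CCCC(C)(C)/C=C/[N+](=O)[O-]
F6 | step 12 | 2-(trimethylsilyl)ethyl (2E,6E,12E)-6-(1-hydroxypropan-2-yl)-3,7,11,11-tetramethyl-13-nitrotrideca-2,6,12-trienoate | OCC(C)/C(CC/C(C)=C/C(=O)OCC[Si](C)(C)C)=C(C)/CCCC(C)(C)/C=C/[N+](=O)[O-]
F7 | step 12 | 2-(trimethylsilyl)ethyl (2E,6E,12E)-3,7,11,11-tetramethyl-13-nitro-6-(1-oxopropan-2-yl)trideca-2,6,12-trienoate | O=CC(C)/C(CC/C(C)=C/C(=O)OCC[Si](C)(C)C)=C(C)/CCCC(C)(C)/C=C/[N+](=O)[O-]
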